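**Retrosynthetic overview**
1. Huazhongilexin 14 is the C2-symmetric all-trans 2,5-diaryl-3,4-bis(hydroxymethyl)tetrahydrofuran. Both aryl C1–C2/C5 bonds are cut in one operation, giving two molecules of 2,6-dimethoxyphenol 11 and the aryl-free bis-acetal 10, a protected (2R,3R)-2,3-bis(hydroxymethyl)succinaldehyde; the second bond joins 11 to the aryl-bearing tetrahydrofuran 12 formed in the flask.
2. Enabling feature: the C2 axis through ring O1 and the midpoint of C3–C4 makes C2 and C5 equivalent aldehyde-level carbons. Each is bonded to O1, to a CH2O-bearing stereocentre (C3 or C4, mutually trans) and to aryl C1, which lies para to the phenol OH, the open nucleophilic carbon of 11. The all-trans array is what attack anti to C3/C4, backed by equilibration, should deliver.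
3. 10 ⇐ ozonolysis/acetalization of dipropenyl 8 ⇐ olefin migration in diallyl 7 ⇐ diol 6 ⇐ oxidative enolate homocoupling of imide 3 (C3–C4 bond, both stereocentres from one oxazolidinone auxiliary).
4. Ring order: the tetrahydrofuran ring is closed first (step 6, as the cyclic bis-acetal); the two benzene rings are bought and attached last (step 7).

Key step: step 7

Remark on the chemistry: the acetal carbons of 10 (C2, C5) and 12 (C5) are anomer mixtures and the alkenes of 8 an E/Z mixture; they are drawn without, or with one, configuration because steps 6 and 7 erase them.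

**Step 1**
Reactants: 1 (S)-4-benzyloxazolidin-2-one; 2 pent-4-enoyl chloride
Product: 3 (S)-4-benzyl-3-(pent-4-enoyl)oxazolidin-2-one
Conditions: Et3N, DMAP (cat.), CH2Cl2, 0 °C → rt
Reagents that add atoms: none
Why: DMAP-catalysed N-acylation of an oxazolidinone by an acid chloride (nucleophilic acyl substitution) is routine and touches no stereocentre.

**Step 2**
Reactants: 3 (S)-4-benzyl-3-(pent-4-enoyl)oxazolidin-2-one (two molecules)
Product: 5 (4S,4'S)-3,3'-[(2R,3R)-2,3-di(prop-2-en-1-yl)butanedioyl]bis(4-benzyloxazolidin-2-one), via lithium Z-enolate 4 (not isolated)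
Conditions: LiN(iPr)2 (1.1 equiv), THF, −78 °C; then TiCl4 (1.1 equiv), −78 °C → rt
Reagents that add atoms: none
Why: Oxidative homocoupling of a chelated N-acyl oxazolidinone enolate: TiCl4 (tetravalent titanium) transmetalates the Z-enolate and oxidizes it by one electron (ending as trivalent titanium), and the two α-carbons join on the enolate faces opposite the benzyl group of each auxiliary, which should set both new stereocentres as R and make the C2-symmetric R,R dimer the main isomer, separable from the minor R,S isomer by chromatography or crystallization.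

**Step 3**
Reactants: 5 (4S,4'S)-3,3'-[(2R,3R)-2,3-di(prop-2-en-1-yl)butanedioyl]bis(4-benzyloxazolidin-2-one)
Product: 6 (2R,3R)-2,3-di(prop-2-en-1-yl)butane-1,4-diol
Conditions: LiBH4, MeOH (2 equiv per imide), THF, 0 °C → rt
Reagents that add atoms: none
Why: Hydride reduction of N-acyl oxazolidinones to primary alcohols with LiBH4 cleaves both auxiliaries without base, so the two α-stereocentres should not epimerize.

**Step 4**
Reactants: 6 (2R,3R)-2,3-di(prop-2-en-1-yl)butane-1,4-diol
Product: 7 (4R,5R)-4,5-bis{[(tert-butyldiphenylsilyl)oxy]methyl}octa-1,7-diene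
Conditions: TBDPSCl (2.3 equiv), imidazole, DMF, rt
Reagents that add atoms: tert-butyl(chloro)diphenylsilane, CC(C)(C)[Si](Cl)(c1ccccc1)c1ccccc1
Why: Standard imidazole-mediated silylation of primary alcohols; the tert-butyldiphenylsilyl ether is chosen because it should survive hot RuHCl(CO)(PPh3)3, ozone, PPTS in methanol and cold BF3·OEt2 and is too hindered to trap the oxocarbenium ions of step 7.

**Step 5**
Reactants: 7 (4R,5R)-4,5-bis{[(tert-butyldiphenylsilyl)oxy]methyl}octa-1,7-diene
Product: 8 (2E,4R,5R,6E)-4,5-bis{[(tert-butyldiphenylsilyl)oxy]methyl}octa-2,6-diene (expected as an E/Z mixture, used as such)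
Conditions: RuHCl(CO)(PPh3)3 (5 mol %), toluene, 80 °C
Reagents that add atoms: none
Why: Ruthenium hydride-catalysed olefin isomerization (hydrometalation/β-hydride elimination) moves each terminal double bond one position to the more stable 1-propenyl group, and the C4/C5 stereocentres should persist because a further migration would need ruthenium on the congested tertiary carbon.

**Step 6**
Reactants: 8 (2E,4R,5R,6E)-4,5-bis{[(tert-butyldiphenylsilyl)oxy]methyl}octa-2,6-diene
Product: 10 (3R,4R)-3,4-bis{[(tert-butyldiphenylsilyl)oxy]methyl}-2,5-dimethoxytetrahydrofuran (anomer mixture), via dialdehyde 9 (not isolated)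
Conditions: O3, CH2Cl2/MeOH, −78 °C; Me2S, −78 °C → rt; then PPTS (cat.), MeOH, rt
Reagents that add atoms: ozone, [O-][O+]=O; methanol, CO
Why: Ozonolysis with reductive work-up cuts both propenyl groups to dialdehyde 9, which in acidic methanol closes by 5-exo-trig addition of a hemiacetal OH to the second carbonyl and methanol exchange to the cyclic bis-acetal (the behaviour of succinaldehyde itself); the non-basic medium should prevent α-epimerization and β-elimination of the silyloxy groups, and the two new acetal centres form as anomer mixtures that are erased in step 7.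

**Step 7**
Reactants: 10 (3R,4R)-3,4-bis{[(tert-butyldiphenylsilyl)oxy]methyl}-2,5-dimethoxytetrahydrofuran; 11 2,6-dimethoxyphenol (2.2 equiv)
Product: 13 4,4'-[(2S,3R,4R,5S)-3,4-bis{[(tert-butyldiphenylsilyl)oxy]methyl}tetrahydrofuran-2,5-diyl]bis(2,6-dimethoxyphenol), via mono-aryl acetal 12 (not isolated)
Conditions: BF3·OEt2 (3 equiv), CH2Cl2, −78 → −20 °C; NaHCO3 quench at −20 °C
Reagents that add atoms: none
Why: BF3·OEt2 ionizes one anomeric C–OMe bond of 10 to a five-membered cyclic oxocarbenium ion, which is attacked by C4 of 11 (para to OH) and rearomatizes to the mono-aryl acetal 12; ionization of the remaining C5–OMe bond and a second Friedel–Crafts attack then forge the aryl C1–C2 bond that joins the second aryl ring to the aryl-bearing tetrahydrofuran. The closest known reaction type is the Lewis-acid Friedel–Crafts arylation of 2-alkoxytetrahydrofurans (lactol methyl ethers) by electron-rich arenes used for 2,5-diaryl-3,4-dialkyltetrahydrofurans, here run twice in one flask on a succinaldehyde bis-acetal. No ring is closed: the tetrahydrofuran ring made in step 6 persists because exocyclic C–OMe ionization to the ring oxocarbenium ion is faster than endocyclic cleavage. The new stereocentres C2 and C5 are each controlled by the adjacent stereocentre (C3, C4): the arene adds to the oxocarbenium face opposite the neighbouring CH2OTBDPS group (2,3-trans and 4,5-trans), and because C3 and C4 are trans the two additions give the C2-symmetric all-trans (2S,3R,4R,5S) isomer, which is also the thermodynamic isomer reachable by reversible p-hydroxybenzylic C–O ionization on brief warming. The step needs para (C4) regioselectivity on the phenol, secured by para activation from the free OH, by the methoxy groups blocking both ortho positions and by their hindering C3/C5 toward a secondary α-branched electrophile; it also needs to stop at the diaryl ether, secured by low temperature, only a slight excess of 11 and the far easier ionization of an O,O-acetal than of a benzylic ether.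

**Step 8**
Reactants: 13 4,4'-[(2S,3R,4R,5S)-3,4-bis{[(tert-butyldiphenylsilyl)oxy]methyl}tetrahydrofuran-2,5-diyl]bis(2,6-dimethoxyphenol)
Product: 14 Huazhongilexin, 4,4'-[(2S,3R,4R,5S)-3,4-bis(hydroxymethyl)tetrahydrofuran-2,5-diyl]bis(2,6-dimethoxyphenol)
Conditions: Bu4NF, AcOH (1:1), THF, 0 °C → rt
Reagents that add atoms: none
Why: Fluoride-induced cleavage of the Si–O bonds (desilylation) buffered with acetic acid should free both primary alcohols without ionizing or epimerizing the p-hydroxybenzylic ether centres.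

**Compound list**
1 | (S)-4-benzyloxazolidin-2-one | O=C1N[C@@H](Cc2ccccc2)CO1 | starting material
2 | pent-4-enoyl chloride | C=CCCC(=O)Cl | starting material
3 | (S)-4-benzyl-3-(pent-4-enoyl)oxazolidin-2-one | C=CCCC(=O)N1[C@@H](Cc2ccccc2)COC1=O | intermediate
4 | lithium (Z)-1-[(S)-4-benzyl-2-oxooxazolidin-3-yl]penta-1,4-dien-1-olate (enolate of 3, not isolated) | C=CC/C=C(\O[Li])N1[C@@H](Cc2ccccc2)COC1=O | intermediate
5 | (4S,4'S)-3,3'-[(2R,3R)-2,3-di(prop-2-en-1-yl)butanedioyl]bis(4-benzyloxazolidin-2-one) | C=CC[C@@H](C(=O)N1[C@@H](Cc2ccccc2)COC1=O)[C@@H](CC=C)C(=O)N1[C@@H](Cc2ccccc2)COC1=O | intermediate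
6 | (2R,3R)-2,3-di(prop-2-en-1-yl)butane-1,4-diol | C=CC[C@@H](CO)[C@@H](CC=C)CO | intermediate
7 | (4R,5R)-4,5-bis{[(tert-butyldiphenylsilyl)oxy]methyl}octa-1,7-diene | C=CC[C@@H](CO[Si](c1ccccc1)(c1ccccc1)C(C)(C)C)[C@@H](CC=C)CO[Si](c1ccccc1)(c1ccccc1)C(C)(C)C | intermediate
8 | (2E,4R,5R,6E)-4,5-bis{[(tert-butyldiphenylsilyl)oxy]methyl}octa-2,6-diene (E/Z mixture, E,E isomer drawn) | C/C=C/[C@@H](CO[Si](c1ccccc1)(c1ccccc1)C(C)(C)C)[C@@H](/C=C/C)CO[Si](c1ccccc1)(c1ccccc1)C(C)(C)C | intermediate
9 | (2R,3R)-2,3-bis{[(tert-butyldiphenylsilyl)oxy]methyl}butanedial (not isolated) | O=C[C@@H](CO[Si](c1ccccc1)(c1ccccc1)C(C)(C)C)[C@@H](C=O)CO[Si](c1ccccc1)(c1ccccc1)C(C)(C)C | intermediate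
10 | (3R,4R)-3,4-bis{[(tert-butyldiphenylsilyl)oxy]methyl}-2,5-dimethoxytetrahydrofuran (anomer mixture at C2 and C5) | COC1OC(OC)[C@@H](CO[Si](c2ccccc2)(c2ccccc2)C(C)(C)C)[C@@H]1CO[Si](c1ccccc1)(c1ccccc1)C(C)(C)C | intermediate
11 | 2,6-dimethoxyphenol | COc1cccc(OC)c1O | starting material
12 | 4-[(2S,3R,4R)-3,4-bis{[(tert-butyldiphenylsilyl)oxy]methyl}-5-methoxytetrahydrofuran-2-yl]-2,6-dimethoxyphenol (C5 anomers, not isolated) | COc1cc([C@H]2OC(OC)[C@@H](CO[Si](c3ccccc3)(c3ccccc3)C(C)(C)C)[C@@H]2CO[Si](c2ccccc2)(c2ccccc2)C(C)(C)C)cc(OC)c1O | intermediate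
13 | 4,4'-[(2S,3R,4R,5S)-3,4-bis{[(tert-butyldiphenylsilyl)oxy]methyl}tetrahydrofuran-2,5-diyl]bis(2,6-dimethoxyphenol) | COc1cc([C@H]2O[C@H](c3cc(OC)c(O)c(OC)c3)[C@@H](CO[Si](c3ccccc3)(c3ccccc3)C(C)(C)C)[C@@H]2CO[Si](c2ccccc2)(c2ccccc2)C(C)(C)C)cc(OC)c1O | intermediate
14 | Huazhongilexin, 4,4'-[(2S,3R,4R,5S)-3,4-bis(hydroxymethyl)tetrahydrofuran-2,5-diyl]bis(2,6-dimethoxyphenol) | COc1cc([C@H]2O[C@H](c3cc(OC)c(O)c(OC)c3)[C@@H](CO)[C@@H]2CO)cc(OC)c1O | target

**Totals**
Total step count: 8. Longest linear sequence: 8 steps (1 + 2 → 14); 11 is bought and enters at step 7.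

**Steps most likely to fail**

Step 7. The phenol may be attacked at C3 instead of C4. The p-hydroxybenzylic ether bonds of 12 or 13 may ionize and be captured by excess phenol (ring-opened over-arylation) or by the other aryl ring (cyclization to an aryltetralin). Equilibration to the all-trans isomer may also stay incomplete. The fallback, organometallic addition followed by cyclodehydration, sets out from dialdehyde 9, taken crude from step 6 after the Me2S work-up without the methanolic acid. [4-(Benzyloxy)-3,5-dimethoxyphenyl]magnesium bromide F1 (from 2-(benzyloxy)-5-bromo-1,3-dimethoxybenzene and Mg in THF) is added at −78 °C and should give (2R,3R)-1,4-bis[4-(benzyloxy)-3,5-dimethoxyphenyl]-2,3-bis{[(tert-butyldiphenylsilyl)oxy]methyl}butane-1,4-diol F2 as a mixture of carbinol epimers, with the aryl position fixed by the metal. Acid-mediated cyclodehydration (TsOH cat. or BF3·OEt2, CH2Cl2, 0 °C) through the p-alkoxybenzylic cation is reversible and should funnel the epimers to (2S,3R,4R,5S)-2,5-bis[4-(benzyloxy)-3,5-dimethoxyphenyl]-3,4-bis{[(tert-butyldiphenylsilyl)oxy]methyl}tetrahydrofuran F3. Hydrogenolysis of the two aryl benzyl ethers (H2, Pd/C, EtOAc) comes back to the route at 13.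

Step 2. Facial control in the radical-type coupling may be incomplete, giving much of the R,S dimer, or the enolate may be quenched back to 3 so that conversion stays low. The fallback, a stepwise stereospecific alkylation, sets out from 3. Deprotonation with NaN(SiMe3)2 (THF, −78 °C) gives sodium (Z)-1-[(S)-4-benzyl-2-oxooxazolidin-3-yl]penta-1,4-dien-1-olate F4. This is alkylated with methyl (R)-2-{[(trifluoromethyl)sulfonyl]oxy}pent-4-enoate F5 (from methyl (R)-2-hydroxypent-4-enoate, (CF3SO2)2O and 2,6-lutidine), with SN2 inversion at the triflate carbon and auxiliary control at the enolate carbon. The product should be methyl (2R,3R)-2-(prop-2-en-1-yl)-3-[(S)-4-benzyl-2-oxooxazolidine-3-carbonyl]hex-5-enoate F6. LiBH4 reduces imide and ester together, and the route is rejoined at diol 6.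

Step 5. One allyl group may fail to migrate, or migration may run on into the tertiary allylic position and destroy the C4/C5 stereocentres. The fallback, a one-carbon degradation without olefin migration, sets out from 7. Ozonolysis (O3, CH2Cl2, −78 °C; Me2S) should give (3R,4R)-3,4-bis{[(tert-butyldiphenylsilyl)oxy]methyl}hexanedial F7. Condensation with piperidine (toluene, molecular sieves) gives 1,1'-[(1E,3R,4R,5E)-3,4-bis{[(tert-butyldiphenylsilyl)oxy]methyl}hexa-1,5-diene-1,6-diyl]dipiperidine F8, in which the stereocentres are not enolizable. Ozonolysis of the two enamine double bonds (O3, CH2Cl2, −78 °C; Me2S) comes back to the route at dialdehyde 9, which is acetalized to 10 as in step 6.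

**Further compounds**
F1 | step 7 | [4-(benzyloxy)-3,5-dimethoxyphenyl]magnesium bromide | COc1cc([Mg]Br)cc(OC)c1OCc1ccccc1
F2 | step 7 | (2R,3R)-1,4-bis[4-(benzyloxy)-3,5-dimethoxyphenyl]-2,3-bis{[(tert-butyldiphenylsilyl)oxy]methyl}butane-1,4-diol (carbinol epimers) | COc1cc(C(O)[C@@H](CO[Si](c2ccccc2)(c2ccccc2)C(C)(C)C)[C@H](CO[Si](c2ccccc2)(c2ccccc2)C(C)(C)C)C(O)c2cc(OC)c(OCc3ccccc3)c(OC)c2)cc(OC)c1OCc1ccccc1
F3 | step 7 | (2S,3R,4R,5S)-2,5-bis[4-(benzyloxy)-3,5-dimethoxyphenyl]-3,4-bis{[(tert-butyldiphenylsilyl)oxy]methyl}tetrahydrofuran | COc1cc([C@H]2O[C@H](c3cc(OC)c(OCc4ccccc4)c(OC)c3)[C@@H](CO[Si](c3ccccc3)(c3ccccc3)C(C)(C)C)[C@@H]2CO[Si](c2ccccc2)(c2ccccc2)C(C)(C)C)cc(OC)c1OCc1ccccc1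
F4 | step 2 | sodium (Z)-1-[(S)-4-benzyl-2-oxooxazolidin-3-yl]penta-1,4-dien-1-olate | C=CC/C=C(\O[Na])N1[C@@H](Cc2ccccc2)COC1=O
F5 | step 2 | methyl (R)-2-{[(trifluoromethyl)sulfonyl]oxy}pent-4-enoate | C=CC[C@@H](OS(=O)(=O)C(F)(F)F)C(=O)OC
F6 | step 2 | methyl (2R,3R)-2-(prop-2-en-1-yl)-3-[(S)-4-benzyl-2-oxooxazolidine-3-carbonyl]hex-5-enoate | C=CC[C@@H](C(=O)N1[C@@H](Cc2ccccc2)COC1=O)[C@@H](CC=C)C(=O)OC
F7 | step 5 | (3R,4R)-3,4-bis{[(tert-butyldiphenylsilyl)oxy]methyl}hexanedial | O=CC[C@@H](CO[Si](c1ccccc1)(c1ccccc1)C(C)(C)C)[C@@H](CC=O)CO[Si](c1ccccc1)(c1ccccc1)C(C)(C)C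
F8 | step 5 | 1,1'-[(1E,3R,4R,5E)-3,4-bis{[(tert-butyldiphenylsilyl)oxy]methyl}hexa-1,5-diene-1,6-diyl]dipiperidine | N1(CCCCC1)/C=C/[C@@H](CO[Si](c1ccccc1)(c1ccccc1)C(C)(C)C)[C@@H](/C=C/N1CCCCC1)CO[Si](c1ccccc1)(c1ccccc1)C(C)(C)C
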